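Readings and results come from a simulation from invented constants, noise included.

- If a flask stops with substrate still present, as noon does with 30.3% of left-handed substrate read at 5.00 d, I look to the partner as the likely limiting reagent, shared between the reaction and its own decay.

the same everywhere: left-handed substrate 20 mM; right-handed substrate 20 mM; free catalyst 50 µM

| flask | partner | racemization catalyst | remark | time |
|---|---|---|---|---|
| dusk | 40 mM | 0.56 mM | run made earlier |  |
| noon | 40 mM | 0.88 mM | run made earlier |  |
| flask | 40.0 mM | 0.40 mM |  | 4.0 d |

- dusk (time / d: left-handed product / %, right-handed product / %, left-handed substrate / %): 0.417: 28.6, 6.2, 32.9; 0.625: 32.6, 7.0, 30.2; 0.833: 32.8, 7.4, 30.9; 1.25: 34.2, 8.4, 29.8; 2.08: 34.1, 6.9, 28.8; 3.00: 33.7, 7.3, 29.1; 5.00: 34.6, 8.3, 28.4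
- noon (time / d: left-handed product / %, right-handed product / %, left-handed substrate / %): 0.250: 23.7, 4.8, 34.9; 0.833: 33.9, 7.4, 30.7; 1.25: 34.2, 7.0, 28.9; 2.08: 34.0, 7.6, 28.8; 3.00: 34.1, 7.1, 29.4; 4.00: 34.6, 7.4, 28.3; 5.00: 34.8, 7.6, 30.3

(each reading ± 0.5 percentage points)

- free catalyst is single-handed; left-handed substrate and right-handed substrate are mirror images of each other, charged as a racemate, each of them at the stated concentration
- the numbers in the tables scatter by 0.5 percentage points (one standard deviation)
- what may be going on: partner + free catalyst + left-handed substrate -> free catalyst + left-handed product; partner + free catalyst + right-handed substrate -> free catalyst + right-handed product; left-handed substrate + racemization catalyst <-> right-handed substrate + racemization catalyst; partner -> decomposed reagent; partner + free catalyst -> spent catalyst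
- an excess is below zero if the other one leads

1. left-handed product and right-handed product together, in percent of the left-handed substrate and right-handed substrate charged together, at 4.0 d
2. excess of left-handed product over right-handed product in the product at 4.0 d
3. whether the exchange between left-handed substrate and right-handed substrate keeps pace with the reaction: how far the product's excess at 4.0 d gets from its value without exchange to its value with instant exchange (above 80% keeps pace, below 20% hardly takes part, else lags behind)

- I hold the free catalyst steady and the leftover substrate racemic, so the reaction goes as partner times substrate and the decay as partner, and the partner cancels from their ratio.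
- Let c be the fraction of substrate converted, u the fraction left, and b the partner charge as a fraction of the substrate charge; then b = c − κ ln u.
- The two products together, read from 2.08 d on, average 41.6% in dusk and 41.8% in noon, so I read c as 41.7% at b = 1.00.
- That gives κ = 1.08, the partner lost to decay for each partner used in reaction at full substrate charge.
- The flask has b = 1.00, the same as both runs, so I expect 41.7%.
- κ holds no racemization catalyst, so I take the yield from it and not the excess.
- The forecast gives a yield of 41.3% and an excess of 61.5% and says the exchange lags behind, holding that “exchange is fast overall. However, the reaction is also fast”.
- The flask gives a yield of 41.6% and an excess of 64.0%, and the exchange keeps pace: the excess gets 91% of the way, which is where the forecast parts from it.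

    partner + free catalyst + left-handed substrate → free catalyst + left-handed product (k = 23.0 M⁻² s⁻¹)
    partner + free catalyst + right-handed substrate → free catalyst + right-handed product (k = 4.90 M⁻² s⁻¹)
    left-handed substrate + racemization catalyst ⇌ right-handed substrate + racemization catalyst, rate k3*[racemization catalyst]*[left-handed substrate] forward; the back reaction follows from the equilibrium constant (k = 0.660 M⁻¹ s⁻¹)
    partner → decomposed reagent (k = 2.80 × 10⁻⁵ s⁻¹)
    partner + free catalyst → spent catalyst (k = 1.70 × 10⁻⁴ M⁻¹ s⁻¹)

- The neighbour flask charged with 24 mM of partner has b = 0.600, and taking the logarithm to its second term with the same κ gives c = 27.0%. It gives 27.0%, at an excess of 64.3%, with partner at 0% of its charge and 73% of the left-handed substrate charge left.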